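A direct plan would alkylate the phenol of methyl p-coumarate A1 to its 2-methylbut-3-yn-2-yl ether A2, would semihydrogenate A2 to the 1,1-dimethylallyl ether A3 and would rearrange A3 by heat to the ortho-prenyl phenol A4. A4 would then capture the ketene from photochemical Wolff rearrangement of the lactic acid derived diazoketone A5. Its weakest steps would be the alkyne semihydrogenation, which would have to stop at the alkene and spare the cinnamate C=C; the photochemical ketene generation and capture, in which loss of acetic acid, O–H insertion and E/Z isomerisation would compete; and the four operations that would be spent on one prenyl group, which would add length without adding complexity.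

The benzene ring is not functionalised but built: its C2–C3 and C4–C5 bonds are formed by an inverse-demand Diels–Alder reaction between a 2-pyrone that carries the acrylate (ring C1, C2, C5, C6) and a siloxyalkyne that carries the prenyl group and the oxygen (ring C3, C4), followed by loss of CO2. The step exploits the para relation of the C4 oxygen to the acceptor at C1 and places the prenyl group at C3 without any phenol alkylation, ether, semihydrogenation or sigmatropic shift. The aryl silyl ether so formed exchanges silicon for the chiral-pool (S)-3-acetoxybutanoyl group under fluoride catalysis, so no diazoketone, photolysis or ketene is needed.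

Key step: step 4

Assumption: 5-bromo-2H-pyran-2-one, ethynylmagnesium bromide (0.5 M in THF) and (S)-3-hydroxybutanoic acid are taken as catalogue chemicals.

Step 1
Reactants: 1 5-bromo-2H-pyran-2-one; 2 methyl acrylate
Product: 3 methyl (E)-3-(2-oxo-2H-pyran-5-yl)prop-2-enoate
Conditions: Pd(OAc)2 (5 mol%), Bu4NCl (1 equiv), NaHCO3 (2.5 equiv), 2 (3 equiv), DMF, 60 °C, Ar
Reagents that add atoms: none
Why: Mizoroki–Heck reaction in its ligand-free phase-transfer variant, in which zerovalent palladium inserts into the C5–Br bond of the pyrone, syn carbopalladation of the acrylate and syn β-hydride elimination give the E alkene, and the solid bicarbonate base and moderate temperature should spare the base-sensitive lactone and outrun any Diels–Alder reaction of the pyrone with the acrylate.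

Step 2
Reactants: 4 prenyl bromide (1-bromo-3-methylbut-2-ene); 5 ethynylmagnesium bromide
Product: 6 5-methylhex-4-en-1-yne
Conditions: 5 (2.5 equiv, 0.5 M in THF), CuBr·SMe2 (5 mol%), 4 added slowly, THF, 0 °C to rt; NH4Cl (aq); fractional distillation (or use as a titrated THF solution)
Reagents that add atoms: none
Why: Copper-catalysed coupling of an alkynyl Grignard reagent with a primary allylic bromide, which should join the acetylide to the unhindered CH2 terminus, while excess Grignard reagent and inverse addition suppress double alkylation and the weakly basic medium does not isomerise the skipped enyne.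

Step 3
Reactants: 6 5-methylhex-4-en-1-yne
Product: 9 triisopropyl[(5-methylhex-4-en-1-yn-1-yl)oxy]silane, via lithium acetylide 7 (not isolated), via lithium ynolate 8 (not isolated)
Conditions: LiN(SiMe3)2 (2.2 equiv), t-BuOOH (1.1 equiv, in decane), THF, −78 to 0 °C; then i-Pr3SiOTf (1.2 equiv), −78 to 0 °C; filtration through Et3N-deactivated silica (pentane)
Reagents that add atoms: tert-butyl hydroperoxide, CC(C)(C)OO; triisopropylsilyl trifluoromethanesulfonate, CC(C)[Si](OS(=O)(=O)C(F)(F)F)(C(C)C)C(C)C
Why: Oxidation of a lithium acetylide to the lithium ynolate by the electrophilic oxygen of lithium tert-butyl peroxide, then O-silylation, where the terminal C–H is far more acidic than the skipped CH2 and the bulky triisopropylsilyl triflate should silylate oxygen and not carbon.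

Step 4
Reactants: 3 methyl (E)-3-(2-oxo-2H-pyran-5-yl)prop-2-enoate; 9 triisopropyl[(5-methylhex-4-en-1-yn-1-yl)oxy]silane
Product: 11 methyl (E)-3-[3-(3-methylbut-2-enyl)-4-(triisopropylsilyloxy)phenyl]prop-2-enoate, via bicyclic lactone 10 (not isolated)
Conditions: 9 (1.3 equiv), PhMe (0.5 M), 100 °C, sealed tube, Ar, BHT (1 mol%); flash chromatography
Reagents that add atoms: none
Why: Inverse-electron-demand Diels–Alder reaction of an acceptor-substituted 2-pyrone with a silyl ynol ether, then retro-Diels–Alder loss of CO2; the closest known reaction type is the benzannulation of coumalates with ynamines and alkoxyalkynes, of which the silyl ynol ether is the O-silyl counterpart. The HOMO of 9 is largest on the prenyl-bearing carbon and the LUMO of 3 on pyrone C6, which is the δ-carbon of the lactone and vinylogously activated by the acrylate, so the prenyl-bearing carbon should bond to C6 and the silyloxy-bearing carbon to C3. The carbocycle is closed in the [4+2] mode to the 2-oxabicyclo[2.2.2]octadienone 10, whose cycloreversion expels CO2 and leaves the benzene ring with oxygen para and prenyl meta to the acrylate. No stereocentre remains, because the two bridgehead centres of 10 are lost on aromatisation and the E acrylate is not touched. The step needs regioselectivity and periselectivity (ring diene against the C6=C5–CH=CH dienyl ester and against [2+2] addition at the acrylate), which the s-cis-locked ring diene, the absence of any Lewis acid or soft-metal catalyst and the irreversible CO2 loss should secure. The triisopropylsilyl group should keep the ynol ether from a 1,3-silyl shift to a silylketene at this temperature.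

Step 5
Reactants: 12 (S)-3-hydroxybutanoic acid
Product: 13 (S)-3-acetoxybutanoic acid
Conditions: AcCl (2.5 equiv), neat, 0 °C to rt; volatiles removed in vacuo; brief stir in THF/H2O; extraction
Reagents that add atoms: acetyl chloride, CC(Cl)=O
Why: O-acetylation of the secondary alcohol by an acyl chloride without base, which breaks no bond at C3 and so keeps the S configuration of the chiral-pool acid, any mixed anhydride being hydrolysed in the aqueous stir.

Step 6
Reactants: 13 (S)-3-acetoxybutanoic acid
Product: 14 (S)-3-acetoxybutanoyl fluoride
Conditions: cyanuric fluoride (0.7 equiv), pyridine (1 equiv), CH2Cl2, −15 °C to rt; cold water wash, MgSO4; used without chromatography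
Reagents that add atoms: cyanuric fluoride, Fc1nc(F)nc(F)n1
Why: Acyl fluoride formation with cyanuric fluoride, chosen because acyl fluorides are much less prone than chlorides to ketene formation and to loss of the β-acetoxy group, and the stereocentre is β to the carbonyl and cannot epimerise.

Step 7
Reactants: 11 methyl (E)-3-[3-(3-methylbut-2-enyl)-4-(triisopropylsilyloxy)phenyl]prop-2-enoate; 14 (S)-3-acetoxybutanoyl fluoride
Product: 16 methyl (E)-3-[4-[(3S)-3-acetoxybutanoyl]oxy-3-(3-methylbut-2-enyl)phenyl]prop-2-enoate (CNP0290147.1), via tetrabutylammonium aryloxide 15 (not isolated)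
Conditions: 14 (1.3 equiv), Bu4N[Ph3SiF2] (5 mol%), dry MeCN, −20 to 0 °C; pH 7 phosphate buffer; flash chromatography
Reagents that add atoms: none
Why: Fluoride-catalysed silyl-to-acyl exchange, in which fluoride cleaves the aryl O–Si bond, the aryloxide is acylated at once by the acyl fluoride and fluoride is returned, so the basic aryloxide should never accumulate and loss of acetic acid from the β-acetoxy ester should stay slow at this temperature, with the S centre untouched.

Compound list
1 | 5-bromo-2H-pyran-2-one | O=c1ccc(Br)co1 | starting material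
2 | methyl acrylate | C=CC(=O)OC | starting material
3 | methyl (E)-3-(2-oxo-2H-pyran-5-yl)prop-2-enoate | COC(=O)/C=C/c1ccc(=O)oc1 | intermediate
4 | prenyl bromide, 1-bromo-3-methylbut-2-ene | CC(C)=CCBr | starting material
5 | ethynylmagnesium bromide | C#C[Mg]Br | starting material
6 | 5-methylhex-4-en-1-yne | C#CCC=C(C)C | intermediate
7 | lithium acetylide, lithium 5-methylhex-4-en-1-yn-1-ide | [Li+].[C-]#CCC=C(C)C | intermediate (not isolated)
8 | lithium ynolate, lithium 5-methylhex-4-en-1-yn-1-olate | [Li+].[O-]C#CCC=C(C)C | intermediate (not isolated)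
9 | triisopropyl[(5-methylhex-4-en-1-yn-1-yl)oxy]silane | CC(C)=CCC#CO[Si](C(C)C)(C(C)C)C(C)C | intermediate
10 | bicyclic lactone, methyl (E)-3-[7-(3-methylbut-2-enyl)-3-oxo-8-(triisopropylsilyloxy)-2-oxabicyclo[2.2.2]octa-5,7-dien-6-yl]prop-2-enoate (racemic at the bridgeheads) | O=C1OC2C(CC=C(C)C)=C(O[Si](C(C)C)(C(C)C)C(C)C)C1C=C2/C=C/C(=O)OC | intermediate (not isolated)
11 | methyl (E)-3-[3-(3-methylbut-2-enyl)-4-(triisopropylsilyloxy)phenyl]prop-2-enoate | COC(=O)/C=C/c1ccc(O[Si](C(C)C)(C(C)C)C(C)C)c(CC=C(C)C)c1 | intermediate
12 | (S)-3-hydroxybutanoic acid | C[C@H](O)CC(=O)O | starting material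
13 | (S)-3-acetoxybutanoic acid | C[C@H](OC(C)=O)CC(=O)O | intermediate
14 | (S)-3-acetoxybutanoyl fluoride | C[C@H](OC(C)=O)CC(F)=O | intermediate
15 | tetrabutylammonium aryloxide, tetrabutylammonium 4-[(E)-3-methoxy-3-oxoprop-1-enyl]-2-(3-methylbut-2-enyl)phenolate | CCCC[N+](CCCC)(CCCC)CCCC.COC(=O)/C=C/c1ccc([O-])c(CC=C(C)C)c1 | intermediate (not isolated)
16 | CNP0290147.1, methyl (E)-3-[4-[(3S)-3-acetoxybutanoyl]oxy-3-(3-methylbut-2-enyl)phenyl]prop-2-enoate | COC(=O)/C=C/c1ccc(OC(=O)C[C@H](C)OC(C)=O)c(CC=C(C)C)c1 | target

Total step count: 7
Longest linear sequence: 4 steps (steps 2, 3, 4 and 7)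

Steps most likely to fail

Step 4. The risk is poor periselectivity, with the alkyne adding across the C6=C5–CH=CH dienyl ester or to the acrylate instead of across the ring diene, or thermal decay of the ynol ether before cycloaddition. The fallback sets out from 9 and comes back at 11. The same ring synthesis would be run with commercial methyl coumalate (methyl 2-oxo-2H-pyran-5-carboxylate, COC(=O)c1ccc(=O)oc1), a more electron-poor diene without a side-chain alkene, to give methyl 3-(3-methylbut-2-enyl)-4-(triisopropylsilyloxy)benzoate F1. Reduction with i-Bu2AlH (CH2Cl2, −78 °C) would give [3-(3-methylbut-2-enyl)-4-(triisopropylsilyloxy)phenyl]methanol F2, oxidation with MnO2 (CH2Cl2, rt) would give 3-(3-methylbut-2-enyl)-4-(triisopropylsilyloxy)benzaldehyde F3, and Wittig olefination with Ph3P=CHCO2Me (CH2Cl2, rt) would return to 11 as the E ester.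

Step 7. The risk is base-induced loss of acetic acid from the β-acetoxy acyl group under the aryloxide and fluoride, or slow cleavage of the hindered O–Si bond, so that the exchange stalls. The fallback sets out from 11 and comes back at 16. Desilylation with HF·pyridine (THF/pyridine, 0 °C) would give methyl (E)-3-[4-hydroxy-3-(3-methylbut-2-enyl)phenyl]prop-2-enoate F4 (the same compound as A4). F4 would be esterified with acid 13 by N,N'-diisopropylcarbodiimide and a catalytic amount of 4-(dimethylamino)pyridinium tosylate (CH2Cl2, 0 °C), conditions that keep free base low.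

Step 3. The risk is isomerisation of the skipped enyne to a conjugated allene under the lithium amide, silylation at carbon to a silylketene, or incomplete oxygen transfer to the acetylide. The fallback changes the dienophile from an ynol ether to a ketene acetal; it sets out from 4 and comes back at 16. Alkylation of dilithiated acetic acid (LiN(i-Pr)2, 2 equiv, THF/DMPU) with 4 would give 5-methylhex-4-enoic acid F5. Double deprotonation (LiN(i-Pr)2, 2.2 equiv) and silylation with Me3SiCl would give the ketene bis(trimethylsilyl) acetal 5-methyl-1,1-bis(trimethylsilyloxy)hexa-1,4-diene F6. Heating F6 with pyrone 3 (PhMe, 80 °C) should give, by [4+2] cycloaddition, loss of CO2 and loss of Me3SiOH, methyl (E)-3-[3-(3-methylbut-2-enyl)-4-(trimethylsilyloxy)phenyl]prop-2-enoate F7. F7 would be taken without chromatography into the fluoride-catalysed exchange with 14 under the conditions of step 7.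

Further compounds
F1 | step 4 | methyl 3-(3-methylbut-2-enyl)-4-(triisopropylsilyloxy)benzoate | COC(=O)c1ccc(O[Si](C(C)C)(C(C)C)C(C)C)c(CC=C(C)C)c1
F2 | step 4 | [3-(3-methylbut-2-enyl)-4-(triisopropylsilyloxy)phenyl]methanol | OCc1ccc(O[Si](C(C)C)(C(C)C)C(C)C)c(CC=C(C)C)c1
F3 | step 4 | 3-(3-methylbut-2-enyl)-4-(triisopropylsilyloxy)benzaldehyde | O=Cc1ccc(O[Si](C(C)C)(C(C)C)C(C)C)c(CC=C(C)C)c1
F4 | step 7 | methyl (E)-3-[4-hydroxy-3-(3-methylbut-2-enyl)phenyl]prop-2-enoate | COC(=O)/C=C/c1ccc(O)c(CC=C(C)C)c1
F5 | step 3 | 5-methylhex-4-enoic acid | CC(C)=CCCC(=O)O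
F6 | step 3 | 5-methyl-1,1-bis(trimethylsilyloxy)hexa-1,4-diene | CC(C)=CCC=C(O[Si](C)(C)C)O[Si](C)(C)C
F7 | step 3 | methyl (E)-3-[3-(3-methylbut-2-enyl)-4-(trimethylsilyloxy)phenyl]prop-2-enoate | COC(=O)/C=C/c1ccc(O[Si](C)(C)C)c(CC=C(C)C)c1
A1 | direct plan | methyl p-coumarate, methyl (E)-3-(4-hydroxyphenyl)prop-2-enoate | COC(=O)/C=C/c1ccc(O)cc1
A2 | direct plan | methyl (E)-3-[4-(2-methylbut-3-yn-2-yloxy)phenyl]prop-2-enoate | COC(=O)/C=C/c1ccc(OC(C)(C)C#C)cc1
A3 | direct plan | methyl (E)-3-[4-(2-methylbut-3-en-2-yloxy)phenyl]prop-2-enoate | COC(=O)/C=C/c1ccc(OC(C)(C)C=C)cc1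
A4 | direct plan | methyl (E)-3-[4-hydroxy-3-(3-methylbut-2-enyl)phenyl]prop-2-enoate | COC(=O)/C=C/c1ccc(O)c(CC=C(C)C)c1
A5 | direct plan | (S)-3-acetoxy-1-diazobutan-2-one | C[C@H](OC(C)=O)C(=O)C=[N+]=[N-]
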